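The readings stem from a simulated flask on assumed constants.

- I decided to book each flask by the Z left and not by the Q made. Apart from the 0.4 mol% that E takes, Z is lost at a rate constant times c(Z) times c(X), so ln(Z charged / Z left) simply adds up c(X) over the hours.

common to all: Z 1.1 M; E 0.4 mol%

| flask | J | remark | time |
|---|---|---|---|
| zeta | 0.43 M | run made earlier |  |
| delta | 2.8 M | run made earlier |  |
| Saturday's | 0.300 M |  | 6.0 h |
| Thursday's | 0.600 M |  | 6.0 h |
| Tuesday's | 1.20 M |  | 6.0 h |
| Wednesday's | 2.50 M |  | 6.0 h |

| run | time / h | Q / % | Z / % |
|---|---|---|---|
| zeta | 0.667 | 23.7 | 77.4 |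
| zeta | 1.33 | 32.5 | 67.5 |
| zeta | 2.00 | 38.1 | 62.5 |
| zeta | 3.00 | 40.8 | 58.7 |
| zeta | 4.00 | 43.4 | 56.9 |
| delta | 0.667 | 13.1 | 87.4 |
| delta | 1.33 | 13.4 | 85.9 |
| delta | 2.00 | 13.5 | 85.6 |
| delta | 3.00 | 13.7 | 86.1 |
| delta | 4.00 | 13.4 | 85.9 |

(readings scatter by 0.3 percentage points)

- the numbers in the tables scatter with a standard deviation of 0.3 percentage points
- candidate steps: Z + E -> X + Q; Z + X -> Q + X; 2 X -> D; X + J -> L
- "hardly changes" means that all values lie within two and a half points (for a concentration: within two and a half percent of the largest)

- amount of Q at the end, in percent of the Z charged for Saturday's, Thursday's, Tuesday's, Wednesday's, in this order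
- how that number moves from the first to the last of them (falls, then rises / rises all the way / hardly changes / falls all the way / rises, then falls)

- Delta stalled: Z read 85.9% after 1.33 h and 85.9% after 4.00 h, with a scatter of 0.3 percentage points. Z was still there, so I took X to have stopped making chains.
- The charge of E allows 0.00440 M of X, far below the 2.8 M of J in delta. So c(J) barely moves, and X + J → L is pseudo-first-order, with a lifetime of X that goes as one over c(J).
- Summed over a first-order death, c(X) is its start value times that lifetime. With that death alone, the logarithm at the stall should therefore also go as one over c(J), and multiplying by c(J) should give the same number from flask to flask at the same charges of Z and E.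
- From delta I kept 0.426 M: c(J) times ln(Z charged / Z left) at the stall, the kill product.
- Zeta tested it. After 4.00 h its product was 0.242 M, well below delta's, with Z still falling slowly. At low c(J), then, I took a second loss to be at work, two X giving D, which makes the kill product a ceiling.
- My ceilings for Q, from one minus exp(−product / c(J)), were 75.8%, 50.8%, 29.9% and 15.7%. I expected Wednesday's to land near its ceiling, Saturday's well under it, and Q to fall along the row.
- The forecast stood at 51%, 38%, 25% and 14.4%, shape falls all the way: “falling steadily as J rises”.
- The flasks gave 50.7%, 38.7%, 25.9% and 15.2%, so the number falls all the way.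

    Z + E → X + Q (k = 0.0290 /M/s)
    Z + X → Q + X, rate k2*[X]*[Z] (k = 0.0380 /M/s)
    2 X → D (k = 0.0340 /M/s)
    X + J → L (k = 3.60 × 10⁻⁴ /M/s)

- The largest single effect on the fall from Saturday's to Wednesday's was the loss of X + J to L: with that step taken out, the change of 35 points becomes 0 points. Wednesday's left 84.8% of its Z, a kill product of 0.413 M, close to delta's. Saturday's left 49.3%, a product of 0.212 M, half of delta's. Saturday's fell short because two X going to D took X alongside the loss to L: with the step to D taken out of Saturday's, Q at 6.00 h rises from 50.7% to 75.5%, a product of 0.422 M.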